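**Retrosynthetic overview**
- The target is reached by acid removal of three MOM groups, oxidation at C4 of a cis-(3S,4S)-isoflavan-4-ol, and asymmetric transfer hydrogenation with dynamic kinetic resolution of a flat 6,5'-diprenylisoflavone. C3 is set in that last operation.
- Both prenyl groups come from one double Stille coupling on a 6-iodo-5'-bromoisoflavone. The iodine is placed ortho to the free, chelated 5-OH.
- Ring C (O1–C2–C3–C4–C4a–C8a) comes from a one-carbon ring expansion. C3 is cut out together with ring B as an "aryl carbyne". This leaves the five-membered furan ring (O1–C2–C3–C3a–C7a) of a 3-silyloxybenzofuran and an arylchlorodiazirine.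
- Enabling feature: C3, the only ring-C carbon that bears ring B, lies between C2 (bound to O1) and the carbonyl carbon C4. Without it, C2 and C4 form an enol-ether double bond with an oxygen donor at each end (O1, and the C4 oxygen as O–Si). This bond is the best carbene acceptor in the molecule, and the two donors also push the cyclopropane open.
- Ring order: rings A and B and the five-membered O-ring are bought. The five-membered ring becomes ring C in step 8, and no other ring is made.

Key step: step 8

Remark: CIP analysis of the given SMILES gives (3S). The sense of induction of the (S,S)-Ru catalyst is assigned by the usual model for aryl ketones ((S,S) gives 4S; the cis relation then gives 3S). Compounds 1, 4 and 18 are taken as purchasable.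

Step 1
Reactants: 1 4,6-dihydroxybenzofuran-3(2H)-one
Product: 2 4-hydroxy-6-(methoxymethoxy)benzofuran-3(2H)-one
Conditions: MOMCl (1.05 equiv), K2CO3 (1.0 equiv), DMF, 0 °C
Reagents that add atoms: chloromethyl methyl ether, COCCl
Why: Williamson-type O-alkylation in which one equivalent of base ionises only the more acidic 6-OH (para to the ketone, not hydrogen-bonded), so the 4-OH next to C3=O should stay free.

Step 2
Reactants: 2 4-hydroxy-6-(methoxymethoxy)benzofuran-3(2H)-one
Product: 3 6-(methoxymethoxy)-3,4-bis(trimethylsilyloxy)benzofuran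
Conditions: Et3N (3 equiv), then TMSOTf (2.3 equiv), CH2Cl2, 0 °C; pentane, filtration under N2, used directly
Reagents that add atoms: trimethylsilyl triflate, C[Si](C)(C)OS(=O)(=O)C(F)(F)F
Why: Soft enolisation and O-silylation, easy here because the enol ether is an aromatic benzofuran, while the same reagent caps the 4-OH and so removes the only O–H bond before the carbene step (excess amine keeps the MOM acetal safe).

Step 3
Reactants: 4 3-bromo-4,5-dihydroxybenzaldehyde
Product: 5 3-bromo-5-hydroxy-4-methoxybenzaldehyde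
Conditions: MeI (1.0 equiv), Li2CO3, DMF, 40 °C
Reagents that add atoms: iodomethane, CI
Why: Regioselective Williamson methylation, since the 4-OH is para to the aldehyde and ortho to bromine and thus clearly the more acidic, so a weak base with one equivalent of MeI should alkylate it alone.

Step 4
Reactants: 5 3-bromo-5-hydroxy-4-methoxybenzaldehyde
Product: 6 3-bromo-4-methoxy-5-(methoxymethoxy)benzaldehyde
Conditions: MOMCl, K2CO3, DMF, 0 → 23 °C
Reagents that add atoms: chloromethyl methyl ether, COCCl
Why: Williamson-type acetal protection of the only remaining phenol, giving a group that is stable to base, hypochlorite, Pd and Ru.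

Step 5
Reactants: 6 3-bromo-4-methoxy-5-(methoxymethoxy)benzaldehyde
Product: 7 3-bromo-4-methoxy-5-(methoxymethoxy)benzonitrile
Conditions: I2, aq NH3 (28 %), THF, 23 °C
Reagents that add atoms: ammonia, N
Why: Oxidative conversion of an aldehyde into a nitrile (aldimine formation, N-iodination, loss of HI) in a basic medium that leaves the MOM ether and the C–Br bond untouched.

Step 6
Reactants: 7 3-bromo-4-methoxy-5-(methoxymethoxy)benzonitrile
Product: 9 3-bromo-4-methoxy-5-(methoxymethoxy)benzamidine hydrochloride, via silylated lithium amidinate 8 (not isolated)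
Conditions: LiHMDS, THF, 0 → 23 °C; then NH4Cl, MeOH, 0 → 23 °C
Reagents that add atoms: lithium hexamethyldisilazide, [Li]N([Si](C)(C)C)[Si](C)(C)C; ammonium chloride, [NH4+].[Cl-]
Why: Addition of the silylamide to the nitrile followed by methanolysis of the N–Si bonds, with ammonium as a proton source strong enough for the amidine but too weak to cleave the MOM ether.

Step 7
Reactants: 9 3-bromo-4-methoxy-5-(methoxymethoxy)benzamidine hydrochloride
Product: 10 3-[3-bromo-4-methoxy-5-(methoxymethoxy)phenyl]-3-chloro-3H-diazirine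
Conditions: aq NaOCl (brine-saturated), DMSO, Et2O–pentane, 0 °C; kept cold, dark and in solution
Reagents that add atoms: sodium hypochlorite, [Na+].[O-]Cl
Why: Graham oxidation (double N-chlorination, base-induced N–N closure and capture of chloride at carbon), in which the amidinium group deactivates the arene against ring chlorination.

Step 8
Reactants: 3 6-(methoxymethoxy)-3,4-bis(trimethylsilyloxy)benzofuran; 10 3-[3-bromo-4-methoxy-5-(methoxymethoxy)phenyl]-3-chloro-3H-diazirine
Product: 15 3-[3-bromo-4-methoxy-5-(methoxymethoxy)phenyl]-5-hydroxy-7-(methoxymethoxy)-4H-chromen-4-one, via arylchlorocarbene 11 (not isolated), via chlorocyclopropane 12 (not isolated), via silyloxybenzopyrylium chloride 13 (not isolated), via 5-O-silyl isoflavone 14 (not isolated)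
Conditions: 10 (2 equiv, slow addition), 4 Å MS, MeCN, 60 °C, dark; evaporation; MeOH, 23 °C
Reagents that add atoms: none
Why: Proposed new method: heating 10 expels N2 and gives the singlet arylchlorocarbene 11, which adds by a concerted [2+1] cheletropic closure to the C2=C3 bond of the furan ring of 3 and so dearomatises it to the cis-fused chlorocyclopropane 12. Ionisation of chloride is coupled to the 2π-disrotatory electrocyclic opening of the three-membered ring (Woodward–Hoffmann–DePuy rule), which breaks the bond opposite to the C–Cl carbon, that is the old C2–C3 bond common to both rings, so that the five-membered ring O1–C2–C3–C3a–C7a turns into the six-membered, aromatic 4-silyloxybenzopyrylium ring of 13 with the aryl-bearing carbon as its new C3. Chloride then takes the silyl group from the C4 oxygen (as Me3SiCl) to give chromen-4-one 14, and methanol removes the labile peri 5-O-silyl group to give 15. The closest known reaction types are the Ciamician–Dennstedt-type carbon insertion of arylchlorodiazirines into indoles and pyrroles, the dihalocarbene ring expansion of cyclic silyl enol ethers to 2-halo-enones and the halocarbene enlargement of benzofurans to chromenes, and only the pairing of an arylchlorocarbene with a 3-silyloxybenzofuran is new. The stereocentres of 12 are transient and need no control, because the fusion can only be cis, both epimers at the C(Cl)Ar carbon should end in the same flat cation 13 (the exo-chloride by stepwise ionisation to the aryl-stabilised cyclopropyl cation), and 15 has no stereocentre. The step needs the carbene to choose this one π bond and the shared bond to break: the first is secured by the two oxygen donors on C2=C3 and by the absence of any other alkene or O–H bond (the prenyl groups are still missing and all phenols are capped), the second by the position of the chloride and by the push of O1 and O–Si toward the pyrylium ion.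

Step 9
Reactants: 15 3-[3-bromo-4-methoxy-5-(methoxymethoxy)phenyl]-5-hydroxy-7-(methoxymethoxy)-4H-chromen-4-one
Product: 16 3-[3-bromo-4-methoxy-5-(methoxymethoxy)phenyl]-5-hydroxy-6-iodo-7-(methoxymethoxy)-4H-chromen-4-one
Conditions: NIS (1.05 equiv), DMF, 0 → 23 °C, dark
Reagents that add atoms: N-iodosuccinimide, O=C1CCC(=O)N1I
Why: Electrophilic aromatic iodination in which ring A is by far the most electron-rich arene and the free, chelated 5-OH directs to its ortho position C6 rather than to C8, as is known for 5-hydroxy-7-alkoxyflavones.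

Step 10
Reactants: 16 3-[3-bromo-4-methoxy-5-(methoxymethoxy)phenyl]-5-hydroxy-6-iodo-7-(methoxymethoxy)-4H-chromen-4-one
Product: 17 3-[3-bromo-4-methoxy-5-(methoxymethoxy)phenyl]-6-iodo-5,7-bis(methoxymethoxy)-4H-chromen-4-one
Conditions: NaH, MOMCl, DMF, 0 °C
Reagents that add atoms: chloromethyl methyl ether, COCCl
Why: Williamson-type protection in which irreversible deprotonation by hydride breaks the chelate of the 5-OH, and the non-nucleophilic base at low temperature spares the base-sensitive C2 of the chromenone.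

Step 11
Reactants: 17 3-[3-bromo-4-methoxy-5-(methoxymethoxy)phenyl]-6-iodo-5,7-bis(methoxymethoxy)-4H-chromen-4-one; 18 tributyl(3-methylbut-2-en-1-yl)stannane
Product: 19 3-[4-methoxy-3-(methoxymethoxy)-5-(3-methylbut-2-en-1-yl)phenyl]-5,7-bis(methoxymethoxy)-6-(3-methylbut-2-en-1-yl)-4H-chromen-4-one
Conditions: 18 (3 equiv), Pd(PPh3)4 (cat.), DMF, 100 °C, degassed
Reagents that add atoms: none
Why: Double Stille coupling at C–I and C–Br, in which reductive elimination from the η3-prenyl palladium aryl at the less hindered CH2 terminus should give the linear prenyl arenes under neutral conditions that spare the chromenone and the MOM groups.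

Step 12
Reactants: 19 3-[4-methoxy-3-(methoxymethoxy)-5-(3-methylbut-2-en-1-yl)phenyl]-5,7-bis(methoxymethoxy)-6-(3-methylbut-2-en-1-yl)-4H-chromen-4-one
Product: 21 (3S,4S)-3-[4-methoxy-3-(methoxymethoxy)-5-(3-methylbut-2-en-1-yl)phenyl]-5,7-bis(methoxymethoxy)-6-(3-methylbut-2-en-1-yl)chroman-4-ol, via racemic isoflavanone 20 (not isolated)
Conditions: RuCl[(S,S)-TsDPEN](p-cymene) (cat.), HCO2H–Et3N (1:1), EtOAc, 40 °C
Reagents that add atoms: none
Why: Noyori–Ikariya asymmetric transfer hydrogenation, known on isoflavones, in which Ru–H first adds 1,4 to give racemic 20, C3 of 20 epimerises fast through the enol in the amine medium, and the (S,S)-catalyst should reduce only the (3S)-ketone to the 4S, cis alcohol, so that both stereocentres are set under catalyst control in a dynamic kinetic resolution while the isolated trisubstituted alkenes stay untouched.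

Step 13
Reactants: 21 (3S,4S)-3-[4-methoxy-3-(methoxymethoxy)-5-(3-methylbut-2-en-1-yl)phenyl]-5,7-bis(methoxymethoxy)-6-(3-methylbut-2-en-1-yl)chroman-4-ol
Product: 22 (3S)-3-[4-methoxy-3-(methoxymethoxy)-5-(3-methylbut-2-en-1-yl)phenyl]-5,7-bis(methoxymethoxy)-6-(3-methylbut-2-en-1-yl)chroman-4-one
Conditions: Dess–Martin periodinane, CH2Cl2, 0 → 23 °C; cold pH 7 work-up, short neutral plug
Reagents that add atoms: none
Why: Dess–Martin oxidation, which is base-free and only weakly acidic, should remove the C4 stereocentre without enolising the new α-aryl ketone, so that C3 keeps its (S) configuration and the alkenes are spared.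

Step 14
Reactants: 22 (3S)-3-[4-methoxy-3-(methoxymethoxy)-5-(3-methylbut-2-en-1-yl)phenyl]-5,7-bis(methoxymethoxy)-6-(3-methylbut-2-en-1-yl)chroman-4-one
Product: 23 (3S)-5,7-dihydroxy-3-[3-hydroxy-4-methoxy-5-(3-methylbut-2-en-1-yl)phenyl]-6-(3-methylbut-2-en-1-yl)chroman-4-one
Conditions: HCl (cat., 0.5 M in MeOH), 0 → 23 °C, stopped at full conversion
Reagents that add atoms: none
Why: Acid-catalysed transacetalisation of the three phenolic MOM ethers to methanol under mild conditions of the kind used for prenylated flavonoids, chosen because base would racemise C3 at once whereas acid-catalysed enolisation and chroman formation should be slow at this temperature.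

**Compound list**
1 | 4,6-dihydroxybenzofuran-3(2H)-one | O=C1COc2cc(O)cc(O)c21 | starting material
2 | 4-hydroxy-6-(methoxymethoxy)benzofuran-3(2H)-one | O=C1COc2cc(OCOC)cc(O)c21 | intermediate
3 | 6-(methoxymethoxy)-3,4-bis(trimethylsilyloxy)benzofuran | C[Si](C)(C)Oc1coc2cc(OCOC)cc(O[Si](C)(C)C)c12 | intermediate
4 | 3-bromo-4,5-dihydroxybenzaldehyde | O=Cc1cc(O)c(O)c(Br)c1 | starting material
5 | 3-bromo-5-hydroxy-4-methoxybenzaldehyde | O=Cc1cc(O)c(OC)c(Br)c1 | intermediate
6 | 3-bromo-4-methoxy-5-(methoxymethoxy)benzaldehyde | O=Cc1cc(OCOC)c(OC)c(Br)c1 | intermediate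
7 | 3-bromo-4-methoxy-5-(methoxymethoxy)benzonitrile | N#Cc1cc(OCOC)c(OC)c(Br)c1 | intermediate
8 | lithium N,N'-bis(trimethylsilyl)-3-bromo-4-methoxy-5-(methoxymethoxy)benzamidinate | [Li]N([Si](C)(C)C)C(=N[Si](C)(C)C)c1cc(OCOC)c(OC)c(Br)c1 | intermediate
9 | 3-bromo-4-methoxy-5-(methoxymethoxy)benzamidine hydrochloride | Cl.N=C(N)c1cc(OCOC)c(OC)c(Br)c1 | intermediate
10 | 3-[3-bromo-4-methoxy-5-(methoxymethoxy)phenyl]-3-chloro-3H-diazirine | ClC1(N=N1)c1cc(OCOC)c(OC)c(Br)c1 | intermediate
11 | [3-bromo-4-methoxy-5-(methoxymethoxy)phenyl]chlorocarbene | Cl[C]c1cc(OCOC)c(OC)c(Br)c1 | intermediate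
12 | 1-[3-bromo-4-methoxy-5-(methoxymethoxy)phenyl]-1-chloro-4-(methoxymethoxy)-6,6b-bis(trimethylsilyloxy)-1a,6b-dihydro-1H-cyclopropa[b]benzofuran (racemic, cis-fused, both C1 epimers) | C[Si](C)(C)OC12C(Oc3cc(OCOC)cc(O[Si](C)(C)C)c31)C2(Cl)c1cc(OCOC)c(OC)c(Br)c1 | intermediate
13 | 3-[3-bromo-4-methoxy-5-(methoxymethoxy)phenyl]-7-(methoxymethoxy)-4,5-bis(trimethylsilyloxy)chromenylium chloride | C[Si](C)(C)Oc1c(-c2cc(OCOC)c(OC)c(Br)c2)c[o+]c2cc(OCOC)cc(O[Si](C)(C)C)c12.[Cl-] | intermediate
14 | 3-[3-bromo-4-methoxy-5-(methoxymethoxy)phenyl]-7-(methoxymethoxy)-5-(trimethylsilyloxy)-4H-chromen-4-one | C[Si](C)(C)Oc1cc(OCOC)cc2occ(-c3cc(OCOC)c(OC)c(Br)c3)c(=O)c12 | intermediate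
15 | 3-[3-bromo-4-methoxy-5-(methoxymethoxy)phenyl]-5-hydroxy-7-(methoxymethoxy)-4H-chromen-4-one | Oc1cc(OCOC)cc2occ(-c3cc(OCOC)c(OC)c(Br)c3)c(=O)c12 | intermediate
16 | 3-[3-bromo-4-methoxy-5-(methoxymethoxy)phenyl]-5-hydroxy-6-iodo-7-(methoxymethoxy)-4H-chromen-4-one | Oc1c(I)c(OCOC)cc2occ(-c3cc(OCOC)c(OC)c(Br)c3)c(=O)c12 | intermediate
17 | 3-[3-bromo-4-methoxy-5-(methoxymethoxy)phenyl]-6-iodo-5,7-bis(methoxymethoxy)-4H-chromen-4-one | COCOc1c(I)c(OCOC)cc2occ(-c3cc(OCOC)c(OC)c(Br)c3)c(=O)c12 | intermediate
18 | tributyl(3-methylbut-2-en-1-yl)stannane | CC(C)=CC[Sn](CCCC)(CCCC)CCCC | starting material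
19 | 3-[4-methoxy-3-(methoxymethoxy)-5-(3-methylbut-2-en-1-yl)phenyl]-5,7-bis(methoxymethoxy)-6-(3-methylbut-2-en-1-yl)-4H-chromen-4-one | COCOc1c(CC=C(C)C)c(OCOC)cc2occ(-c3cc(OCOC)c(OC)c(CC=C(C)C)c3)c(=O)c12 | intermediate
20 | rac-3-[4-methoxy-3-(methoxymethoxy)-5-(3-methylbut-2-en-1-yl)phenyl]-5,7-bis(methoxymethoxy)-6-(3-methylbut-2-en-1-yl)chroman-4-one | COc1c(OCOC)cc(C2COc3cc(OCOC)c(CC=C(C)C)c(OCOC)c3C2=O)cc1CC=C(C)C | intermediate
21 | (3S,4S)-3-[4-methoxy-3-(methoxymethoxy)-5-(3-methylbut-2-en-1-yl)phenyl]-5,7-bis(methoxymethoxy)-6-(3-methylbut-2-en-1-yl)chroman-4-ol (cis) | COc1c(OCOC)cc([C@H]2COc3cc(OCOC)c(CC=C(C)C)c(OCOC)c3[C@H]2O)cc1CC=C(C)C | intermediate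
22 | (3S)-3-[4-methoxy-3-(methoxymethoxy)-5-(3-methylbut-2-en-1-yl)phenyl]-5,7-bis(methoxymethoxy)-6-(3-methylbut-2-en-1-yl)chroman-4-one | COc1c(OCOC)cc([C@H]2COc3cc(OCOC)c(CC=C(C)C)c(OCOC)c3C2=O)cc1CC=C(C)C | intermediate
23 | (3S)-5,7-dihydroxy-3-[3-hydroxy-4-methoxy-5-(3-methylbut-2-en-1-yl)phenyl]-6-(3-methylbut-2-en-1-yl)chroman-4-one | COc1c(O)cc([C@H]2COc3cc(O)c(CC=C(C)C)c(O)c3C2=O)cc1CC=C(C)C | target

Total step count: 14.
Longest linear sequence: 12 steps (steps 3–14, from 4).

**Steps most likely to fail**

1. Step 8 (new method).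
   - What may go wrong: the carbene may be lost to azine formation or to the solvent before it reaches the hindered enol ether. The silyl enol ether may hydrolyse. An outer bond of the cyclopropane may break in place of the shared one, which would keep the five-membered ring.
   - Fallback: the ring expansion is kept, ring B is attached afterwards, and only known reaction types are used. It sets out from 3 and 6 and comes back at 15.
   - Dibromocarbene (CHBr3, KOt-Bu, pentane, −20 °C) should add to 3 to give the dibromocyclopropane F1. On warming, this should open with loss of the silyl bromide to 3-bromo-7-(methoxymethoxy)-5-(trimethylsilyloxy)chromen-4-one F2. Methanol should then give 3-bromo-5-hydroxy-7-(methoxymethoxy)chromen-4-one F3. This is the dihalocarbene ring expansion of a cyclic silyl enol ether.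
   - Aldehyde 6 is decarbonylated (Tsuji–Wilkinson type, Rh/dppp cat., hot diglyme) to 1-bromo-2-methoxy-3-(methoxymethoxy)benzene F4. Sterically controlled Ir-catalysed C–H borylation (B2pin2, [Ir(OMe)(cod)]2, dtbpy) at the only C–H without an ortho neighbour gives the pinacol boronate F5.
   - Suzuki–Miyaura coupling of F3 with F5 (Pd(dppf)Cl2, aq Na2CO3, dioxane, 50 °C) should give 15. The activated C3–Br bond of the bromo-enone should react ahead of the electron-rich aryl bromide.

2. Step 12.
   - What may go wrong: hydride transfer to the electron-rich, peri-substituted C4 carbonyl may be too slow. Racemisation at C3 may not keep pace with the reduction. The very electron-rich benzylic alcohol may ionise in the formic acid medium.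
   - Fallback: the stereocentre is set by protonation and no C4 alcohol is made. It sets out from 19 and comes back at 22.
   - L-Selectride (THF, −78 °C) should add hydride 1,4 to give the lithium enolate F6. This is trapped on oxygen with allyl chloroformate to give the allyl enol carbonate F7.
   - Pd-catalysed decarboxylative asymmetric protonation (Pd(OAc)2, t-Bu-PHOX, HCO2H, 4 Å MS, dioxane, 40 °C) is a reaction type known for isoflavanones and should then give 22. The ligand enantiomer that leads to (3S) has to be fixed in a test run.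

3. Step 14.
   - What may go wrong: the acid may enolise the α-aryl ketone and erode the configuration at C3. It may also add the 5-OH or 7-OH to the neighbouring prenyl double bond.
   - Fallback: the protecting groups are exchanged while the molecule is still flat, and fluoride replaces acid at the end. It sets out from 19 and comes back at 23.
   - HCl in MeOH on 19, which has no stereocentre to lose, should give the free trihydroxy-diprenylisoflavone F8. TBSOTf and 2,6-lutidine give the tris-TBS isoflavone F9.
   - The transfer hydrogenation of step 12 should pass through the racemic tris-TBS isoflavanone F10 to the (3S,4S)-tris-TBS isoflavanol F11.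
   - Dess–Martin oxidation gives the (3S)-tris-TBS isoflavanone F12. HF·pyridine (THF–pyridine, 0 °C) should then set free 23 without strong acid or base.

**Further compounds**
F1 | step 8 | 1,1-dibromo-4-(methoxymethoxy)-6,6b-bis(trimethylsilyloxy)-1a,6b-dihydro-1H-cyclopropa[b]benzofuran (racemic) | C[Si](C)(C)OC12C(Oc3cc(OCOC)cc(O[Si](C)(C)C)c31)C2(Br)Br
F2 | step 8 | 3-bromo-7-(methoxymethoxy)-5-(trimethylsilyloxy)-4H-chromen-4-one | C[Si](C)(C)Oc1cc(OCOC)cc2occ(Br)c(=O)c12
F3 | step 8 | 3-bromo-5-hydroxy-7-(methoxymethoxy)-4H-chromen-4-one | Oc1cc(OCOC)cc2occ(Br)c(=O)c12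
F4 | step 8 | 1-bromo-2-methoxy-3-(methoxymethoxy)benzene | COCOc1cccc(Br)c1OC
F5 | step 8 | 2-[3-bromo-4-methoxy-5-(methoxymethoxy)phenyl]-4,4,5,5-tetramethyl-1,3,2-dioxaborolane | COCOc1cc(B2OC(C)(C)C(C)(C)O2)cc(Br)c1OC
F6 | step 12 | lithium enolate of 20 (lithium 2H-chromen-4-olate) | [Li]OC1=C(COc2cc(OCOC)c(CC=C(C)C)c(OCOC)c12)c1cc(OCOC)c(OC)c(CC=C(C)C)c1
F7 | step 12 | allyl 3-[4-methoxy-3-(methoxymethoxy)-5-(3-methylbut-2-en-1-yl)phenyl]-5,7-bis(methoxymethoxy)-6-(3-methylbut-2-en-1-yl)-2H-chromen-4-yl carbonate | C=CCOC(=O)OC1=C(COc2cc(OCOC)c(CC=C(C)C)c(OCOC)c12)c1cc(OCOC)c(OC)c(CC=C(C)C)c1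
F8 | step 14 | 5,7-dihydroxy-3-[3-hydroxy-4-methoxy-5-(3-methylbut-2-en-1-yl)phenyl]-6-(3-methylbut-2-en-1-yl)-4H-chromen-4-one | COc1c(O)cc(-c2coc3cc(O)c(CC=C(C)C)c(O)c3c2=O)cc1CC=C(C)C
F9 | step 14 | tris-TBS ether of F8 | COc1c(O[Si](C)(C)C(C)(C)C)cc(-c2coc3cc(O[Si](C)(C)C(C)(C)C)c(CC=C(C)C)c(O[Si](C)(C)C(C)(C)C)c3c2=O)cc1CC=C(C)C
F10 | step 14 | racemic tris-TBS isoflavanone | COc1c(O[Si](C)(C)C(C)(C)C)cc(C2COc3cc(O[Si](C)(C)C(C)(C)C)c(CC=C(C)C)c(O[Si](C)(C)C(C)(C)C)c3C2=O)cc1CC=C(C)C
F11 | step 14 | (3S,4S)-tris-TBS isoflavan-4-ol (cis) | COc1c(O[Si](C)(C)C(C)(C)C)cc([C@H]2COc3cc(O[Si](C)(C)C(C)(C)C)c(CC=C(C)C)c(O[Si](C)(C)C(C)(C)C)c3[C@H]2O)cc1CC=C(C)C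
F12 | step 14 | (3S)-tris-TBS isoflavanone | COc1c(O[Si](C)(C)C(C)(C)C)cc([C@H]2COc3cc(O[Si](C)(C)C(C)(C)C)c(CC=C(C)C)c(O[Si](C)(C)C(C)(C)C)c3C2=O)cc1CC=C(C)C
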